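The runs are simulated on assumed constants, noise included.

- The charge of solid substrate, the limiting reagent, is conserved: what the readings no longer show as solid substrate, solid or dissolved, has reacted.

| flask | solid substrate | temperature | remark | time |
|---|---|---|---|---|
| ochre | 0.70 M | −10 °C | run made earlier |  |
| amber | 1 M | 12 °C | run made earlier |  |
| ash | 1.4 M |  | at 20 °C throughout | 10 min |
| birch | 1.4 M |  | at −20 °C until 10 min, from then on at 20 °C | 30 min |

- ochre (time / min: target / %, solid substrate / %): 2.00: 8.5, 87.0; 6.00: 20.7, 60.0; 10.0: 30.4, 34.4; 15.0: 39.8, 1.3; 25.0: 30.5, 0.1
- amber (time / min: target / %, solid substrate / %): 1.50: 4.6, 92.2; 3.00: 9.9, 85.3; 4.00: 13.0, 81.9; 6.00: 20.4, 72.3; 8.00: 26.0, 62.8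

(standard deviation of a reading: 0.5 percentage points)

- solid substrate is a solid; its amount is given per volume of the solution
- at the start none of the solid substrate is in solution
- what has only dissolved of solid substrate counts as not reacted
- a reading or a percentage of target counts all its forms, free or not

* which of the two ends with the higher amount of target, in percent of the solid substrate charged ("neither" if they lie within 2 percentage points) (ash / birch / neither)
* target at the end, in percent of the solid substrate charged, ash
* target at the end, in percent of the solid substrate charged, birch

- From that balance I defined the feed rate, the solid substrate consumed per minute and per volume: the ochre run gave 0.0460 M min⁻¹, and the amber run gave 0.0452 M min⁻¹.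
- These readings agreed across −10 °C and 12 °C and across different charges, so I took the crawl into solution as the rate-limiting step and assumed the same feed at −20 °C and 20 °C.
- On the fastest rung of my ladder, dissolved substrate reacted as it arrived, since the reading, which counts it as unreacted, fell straight from the first point.
- On the next rung, target in the ochre run read 39.8 % at 15.0 min, with solid substrate down to 1.3 %, and 30.5 % at 25.0 min, so in the cold I did not treat target as the last stop and expected the cold stretch of birch to lose a part of what it made.
- The last rung was the emptying time, charge over feed, 30.4 min, longer than the 10 min of ash; ash would therefore consume 32.9 % of its charge and birch 98.6 %.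
- Target per solid consumed read 69.9 % in the amber run and 46.3 % in the ochre run at 10.0 min.
- I used the amber share for warm minutes and the ochre share for cold ones, which gave ash 23.0 % and birch 61.2 %.
- The forecast, holding that “loss is zero-order and nearly independent of temperature”, named birch and gave ash 24 % (19 % to 30 %) and birch 56 % (40 % to 66 %), above my ash figure and below my birch figure.
- The simulation named birch: ash ended at 26.8 % with 67.0 % solid substrate left, where my balance had 67.1 %, and birch ended at 76.3 % with 2.34 % left.

    starting material → intermediate (k = 0.00320 s⁻¹, Ea = 64.0 kJ mol⁻¹)
    starting material → target (k = 0.0120 s⁻¹, Ea = 80.0 kJ mol⁻¹)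
    intermediate → side product (k = 9.80 × 10⁻⁴ s⁻¹, Ea = 85.0 kJ mol⁻¹)
    solid substrate ⇌ starting material, rate k4*(cs4 - [starting material]) while solid is left; crystals form when [starting material] > cs4 (solubility = 1.10 M, k = 7.00 × 10⁻⁴ s⁻¹)
    target ⇌ isomer of the product (K = 5.30, k = 9.00 × 10⁻⁴ s⁻¹, Ea = 68.0 kJ mol⁻¹, ΔH = −58.0 kJ mol⁻¹)
    starting material + target ⇌ idle adduct, settled at all times (K = 0.460 M⁻¹, ΔH = −22.0 kJ mol⁻¹)
    (constants at −20 °C)

- The neighbouring flask was ash read at 40 min instead of 10 min, with amounts and temperature held. Its reading time lies beyond the emptying time of 30.4 min, so the balance put the whole charge past the solid stage, and the flask showed 0 % solid substrate remaining. Ash at 10 min had turned 81.3 % of its consumed solid into target, so that share of the full charge gave 81.3 %. The neighbouring flask held 81.3 % target.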